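## Structural features

The target is a hexaphenolic spiro compound. C2 of a 4,6-dihydroxybenzofuran-3(2H)-one is also C3 of a 2,3-dihydrofuran ring, and that ring is fused to ring A of a kaempferol unit through flavonol C8 and C7–O7. The second sp3 carbon of the dihydrofuran ring is a cyclic hemiketal that carries a hydroxyl and a 4-hydroxyphenyl group and is bonded to O7. The two stereocentres are neighbours: the fully substituted spiro carbon (S; bonded to the benzofuranone ring oxygen, the benzofuranone ketone carbon, flavonol C8 and the hemiketal carbon) and the hemiketal carbon (R). The hemiketal is the fragile point: it ring-opens to an aryl ketone and the O7 phenol, ionises under acid and is benzylic. The free polyphenol is sensitive to oxidants and base, and the spiro ketone is a non-enolisable α-aryloxy ketone that strong nucleophiles can cleave. Because the hemiketal carbon equilibrates, the real stereochemical task is the quaternary spiro carbon alone; the real constitutional task is to join two tetrasubstituted carbons beside it while telling O7 apart from five other phenolic oxygens. The key step exploits the ortho-hydroxybenzyl unit O7–C7–C8–C(spiro): loss of a leaving group from the spiro carbon (normally the nucleophilic α-carbon of the benzofuranone) gives an ortho-quinone methide across C7–C8, and a one-carbon ylide is then stitched between the spiro carbon and O7 to close the dihydrofuran ring.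

## Logic of the disconnections

**18 from 17.** The six phenolic O–H bonds are traced back to O–benzyl bonds. Hydrogenolysis is the one global deprotection that needs neither acid, base nor oxidant, all of which threaten the hemiketal or the polyphenol. The gain is that every earlier intermediate is neutral, soluble and not oxidisable. The demand is that six aryl benzyl ethers fall off while the benzylic hemiketal C–O bonds and the flavonol enone stay.

**17 from 16.** The C–OH bond of the hemiketal carbon is traced back to a C–H bond. This lets the one-carbon unit enter as a simple benzyl group. The C–H bond is benzylic to a 4-alkoxyphenyl ring and α to an ether oxygen, so it is the most hydridic one in the molecule. The demand is an oxidant that takes this hydride and leaves six ordinary benzyl ethers; the configuration of this carbon need not be controlled, since the hemiketal equilibrates.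

**16 from 11 and 13 (through 14 and 15).** The bond from the spiro carbon to the benzylic carbon and the bond from the benzylic carbon to O7 are cut. This removes one ring, two skeletal bonds and both stereocentres at once, and leaves an intact benzofuranone–flavonol biaryl-type unit and a benzyl sulfonium salt. The demand is that the spiro carbon act as an electrophile (as 14) and that one face of it be selected. A hydroxyl at that carbon would be a poor choice for two reasons. Hydroxide is a weak nucleofuge. And once O7 is free, a hemiketal can open to the 1,2-diketone and re-close with either phenol, so the wrong oxygen could end up in the five-membered ring. Compound 11 therefore carries a benzoate, which leaves readily and cannot ring-open.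

**13 from 12.** The C–S bond is cut; the gain is a commercial benzylic chloride. The demand is only a non-nucleophilic counter-ion so that the salt does not revert.

**11 from 10.** The O7–H bond is traced back to an O7–(4-methoxybenzyl) bond. O7 must be masked while the C8–C bond is made, because a free ortho phenol would cyclise onto the ketone. It must then be freed without touching six benzyl ethers or the tertiary benzoate; a brief acidolysis does that.

**10 from 6 and 8 (through 9).** The C8–C2 bond between the flavonol and the benzofuranone and the C2–O bond of the benzoate are cut. This divides the molecule into its two natural halves, each one step from a protected natural-product-type building block. The demand is an enolate arylation with a hindered, electron-rich aryl iodide, and an electrophilic oxygen source that intercepts the air-sensitive arylated enolate before it is handled.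

**8 from 7.** The two O–benzyl bonds are cut, which leads to the commercial dihydroxybenzofuranone. The demand is O- over C-alkylation of an active methylene ketone.

**6 from 5.** The C8–I bond is cut. The demand is regioselective iodination at C8 in preference to C6, which the fully alkylated 5,7-dioxygenated ring A is expected to provide.

**5 from 3 (through 4), 3 from 2, 2 from 1.** The benzyl ethers at O3, O5 and O4′, then the O7–CH2 bond, then the four acetyl groups are removed in turn. The detour through the peracetate is what marks O7: its acetate is the most labile and can be exchanged for an ether in one operation. The demand is mono-selectivity in that exchange.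

## Other disconnections considered

**Alternative 1:** The cut is the aryl ketone bond C3–C3a of the benzofuranone. In the forward sense the tertiary α-aryloxy acid A1, which already contains the furo-fused flavonol and both stereocentres (hemiketal masked as its methyl ketal), would be activated as a mixed trifluoroacetic anhydride; its 3,5-dimethoxyphenoxy ring would then acylate itself to give A2.
- In its favour: the attacking ring is symmetrical and strongly activated, so there is no regiochemical question, and the five-membered closure is a classical Friedel–Crafts acylation. On precedent for the ring-forming event itself this alternative is better than the chosen plan.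
- Against it here: an acylium ion on a carbon that carries an aryloxy and an electron-rich aryl group is prone to lose carbon monoxide to a stabilised oxocarbenium ion, and the acidic medium also endangers the ketal.
- Against it here: the seven O-methyl groups can only be removed by boron trihalide-type reagents, which the spiro ketal is unlikely to survive.
- Against it here: the spiro stereocentre would have to be built beforehand in A1 by a separate enantioselective construction, so the stereochemical problem is moved, not solved.
- Comparison: both plans reach the same skeleton. The alternative is polar and classical where the chosen plan relies on a reactive intermediate. In step economy the chosen plan is ahead, because it brings in the benzofuranone ready-made and ends with one hydrogenolysis.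

**Alternative 2:** The cut is the bond from O7 to the carbon that later becomes the hemiketal carbon. In the forward sense the prochiral di-tert-butyl aryloxy(aryl)malonate A3 would be treated with a chiral BINOL-derived phosphoric acid; the O7 phenol would attack one of the two enantiotopic esters and close the five-membered lactone A4, fixing the quaternary carbon.
- In its favour: A3 is achiral, and the quaternary stereocentre arises catalytically by desymmetrisation, a reaction type with good precedent for hydroxyl nucleophiles on di-tert-butyl malonates. For enantiocontrol of a quaternary carbon this is better founded than hydrogen-bond control over a planar, fully substituted quinone methide, and is named here as the stronger point of the alternative.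
- Equal point: the benzyl ethers allow the same final hydrogenolysis as in the chosen plan.
- Against it here: the O7 phenol of a flavone is a weak nucleophile, and the product is an aryl ester that can re-open.
- Against it here: A3, a malonate with an aryloxy group and a doubly ortho-substituted aryl group on one carbon, is itself hard to assemble.
- Against it here: after A4 three constructive operations remain. These are aryl addition to the lactone carbonyl in the presence of a flavone carbonyl, ester cleavage, and a Friedel–Crafts closure of the benzofuranone with the same decarbonylation risk as in alternative 1.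
- Comparison: the alternative is stronger on the stereo-defining step, the chosen plan on convergence and on the number of steps after the key step (two against at least four).

**Alternative 3:** The cuts are the O1–C7a and C3–C3a bonds of the benzofuranone. In the forward sense fluoride would release the aryne from silyl triflate A6. The tertiary alkoxide of hydroxy ester A5 would add to the aryne carbon remote from the flanking benzyloxy group, and the aryl anion formed next to that group would be acylated by the methyl ester to give A7.
- In its favour: it is the most convergent of the plans, and the 4,6-dioxygenation pattern follows from the innate polarisation of a 3-alkoxyaryne.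
- In its favour: the hemiketal is already at the right oxidation level as a ketal, so no late C–H oxidation is needed. On this point it is better than the chosen plan.
- Equal point: the benzyl ethers give the same final hydrogenolysis as in the chosen plan.
- Against it here: a tertiary alkoxide flanked by a fully substituted ketal carbon is an extremely hindered nucleophile.
- Against it here: the aryl anion can be protonated instead of acylated, and the aryne can react with the flavone carbonyl or the electron-rich rings.
- Against it here: A5 must already be a single enantiomer, so again the spiro stereocentre has to be made earlier by separate chemistry, and A6 needs its own multi-step preparation.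
- Comparison: the alternative avoids the oxidation step and the labile quinone methide, but pays with a longer and less certain route to its two partners. Overall step economy is at best equal to the chosen plan.

Key step: step 9

**Remarks before the steps**

- Assumption on the chemistry: the hemiketal carbon of 18 epimerises by ring opening to the aryl ketone and is taken to rest in the drawn, thermodynamically preferred configuration (hydroxyl on the side of the benzofuranone ketone). Only the spiro carbon is set under kinetic control.
- Structures checked: no error was found in the constitution or configuration of the target or of the annulation product; the spiro carbon has the same spatial arrangement in 16, 17 and 18. Its CIP label changes from R in 16 to S in 17 and 18 only because the neighbouring carbon gains an oxygen.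
- Numbering used in the spiro names: spiro[benzofuran-2(3H),9′(8′H)-furo[2,3-h]chromene], where O7′ is the flavonol O7, C8′ the hemiketal carbon and C9′ (= C2) the spiro carbon.
- Compounds 1, 7 and 12 are commercial.

## Route

Step 1
Reactants: 1 kaempferol
Product: 2 kaempferol 3,5,7,4′-tetraacetate
Conditions: Ac2O, pyridine, DMAP (cat.), 60 °C
Reagents that add atoms: acetic anhydride, CC(=O)OC(C)=O
Why: Exhaustive O-acetylation of a polyphenol under nucleophilic catalysis; the hydrogen-bonded 5-hydroxyl needs the DMAP and mild heating.

Step 2
Reactants: 2 kaempferol 3,5,7,4′-tetraacetate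
Product: 3 7-O-(4-methoxybenzyl)kaempferol 3,5,4′-triacetate
Conditions: 4-methoxybenzyl chloride (1.2 equiv), KI (cat.), K2CO3, acetone, reflux
Reagents that add atoms: 4-methoxybenzyl chloride, COc1ccc(CCl)cc1
Why: Alkylative deacetylation of a flavonol peracetate: the 7-acetate, the ester of the most acidic phenol, is cleaved first by carbonate and the phenoxide is trapped at once by the benzylic iodide formed by Finkelstein exchange. A small excess of halide should hold the reaction at mono-alkylation and so mark O7 alone.

Step 3
Reactants: 3 7-O-(4-methoxybenzyl)kaempferol 3,5,4′-triacetate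
Product: 5 3,5,4′-tri-O-benzyl-7-O-(4-methoxybenzyl)kaempferol, via 7-O-(4-methoxybenzyl)kaempferol 4 (not isolated)
Conditions: K2CO3 (cat.), MeOH–THF, rt; evaporate; BnBr (3.6 equiv), K2CO3, DMF, 70 °C
Reagents that add atoms: benzyl bromide, BrCc1ccccc1
Why: Base-catalysed transesterification frees the three remaining hydroxyls and a Williamson etherification benzylates them, the hydrogen-bonded 5-hydroxyl last. The 4-methoxybenzyl ether is inert to both stages.

Step 4
Reactants: 5 3,5,4′-tri-O-benzyl-7-O-(4-methoxybenzyl)kaempferol
Product: 6 3,5,4′-tri-O-benzyl-8-iodo-7-O-(4-methoxybenzyl)kaempferol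
Conditions: NIS (1.1 equiv), DMF, 40 °C, dark
Reagents that add atoms: N-iodosuccinimide, O=C1CCC(=O)N1I
Why: Electrophilic aromatic iodination; in fully alkylated 5,7-dioxygenated flavones C8 (ortho to O7 and to the ring oxygen, para to O5) is the usual site of halogenation and C6 is shielded by two flanking benzyl-type ethers. No acid is added, so the 4-methoxybenzyl ether is not put at risk.

Step 5
Reactants: 7 4,6-dihydroxybenzofuran-3(2H)-one
Product: 8 4,6-dibenzyloxybenzofuran-3(2H)-one
Conditions: BnBr (2.2 equiv), K2CO3, DMF, rt
Reagents that add atoms: benzyl bromide, BrCc1ccccc1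
Why: Williamson etherification of both phenols; a weak base at room temperature and only a slight excess of halide should keep C-benzylation of the active methylene low.

Step 6
Reactants: 6 3,5,4′-tri-O-benzyl-8-iodo-7-O-(4-methoxybenzyl)kaempferol; 8 4,6-dibenzyloxybenzofuran-3(2H)-one (1.5 equiv)
Product: 10 2-benzoyloxy-4,6-dibenzyloxy-2-[3,5,4′-tribenzyloxy-7-(4-methoxybenzyloxy)flavon-8-yl]benzofuran-3(2H)-one (racemic), via potassium enolate 9 (not isolated)
Conditions: Pd(OAc)2 (5 mol%), 2-dicyclohexylphosphino-2′,4′,6′-triisopropylbiphenyl (10 mol%), K3PO4, toluene, 90 °C, argon; then (BzO)2 (1.3 equiv), THF, 0 °C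
Reagents that add atoms: dibenzoyl peroxide, O=C(OOC(=O)c1ccccc1)c1ccccc1
Why: Palladium-catalysed α-arylation of a ketone enolate with an aryl iodide (oxidative addition to zerovalent palladium formed in situ, enolate transfer, reductive elimination helped by the bulky biarylphosphine); the more acidic product remains as enolate 9, which is air-sensitive and is therefore intercepted in the same flask by electrophilic oxygen transfer from the peroxide (α-benzoyloxylation of an enolate). The benzoate puts a real leaving group on C2 and, unlike a hydroxyl, cannot ring-open to a 1,2-diketone; the new stereocentre is racemic and is erased in step 9.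

Step 7
Reactants: 10 2-benzoyloxy-4,6-dibenzyloxy-2-[3,5,4′-tribenzyloxy-7-(4-methoxybenzyloxy)flavon-8-yl]benzofuran-3(2H)-one
Product: 11 2-benzoyloxy-4,6-dibenzyloxy-2-(3,5,4′-tribenzyloxy-7-hydroxyflavon-8-yl)benzofuran-3(2H)-one (racemic)
Conditions: TFA (5% v/v), anisole (5 equiv), CH2Cl2, 0 °C, short reaction time
Reagents that add atoms: none
Why: Acidolysis of a 4-methoxybenzyl aryl ether, the stabilised benzyl cation being captured by anisole. Plain benzyl ethers and the tertiary benzoate, whose ionisation is held back by the adjacent ketone, should survive the brief cold exposure.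

Step 8
Reactants: 12 4-benzyloxybenzyl chloride
Product: 13 (4-benzyloxybenzyl)dimethylsulfonium tetrafluoroborate
Conditions: Me2S (3 equiv), NaBF4 (1.1 equiv), acetone, rt
Reagents that add atoms: dimethyl sulfide, CSC; sodium tetrafluoroborate, [Na+].F[B-](F)(F)F
Why: SN2 alkylation of the sulfide by a benzylic chloride with anion metathesis; precipitation of NaCl drives it and the non-nucleophilic counter-ion prevents reversal.

Step 9
Reactants: 11 2-benzoyloxy-4,6-dibenzyloxy-2-(3,5,4′-tribenzyloxy-7-hydroxyflavon-8-yl)benzofuran-3(2H)-one; 13 (4-benzyloxybenzyl)dimethylsulfonium tetrafluoroborate (1.5 equiv)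
Product: 16 hexa-O-benzyl 8′-deoxy derivative of 18 (spiro carbon R and benzylic carbon R), via quinone methide 14 (not isolated), via sulfonium ylide 15 (not isolated)
Conditions: Cs2CO3 (3 equiv), 1,1′-(trans-cyclohexane-1,2-diyl)bis{3-[3,5-bis(trifluoromethyl)phenyl]urea} (10 mol%, whichever antipode gives the R spiro carbon of 16), 4 Å molecular sieves, CHCl3, −20 °C
Reagents that add atoms: none
Why: Proposed new method: Cs2CO3 deprotonates the O7 phenol of 11 and the phenoxide expels benzoate through ring A (vinylogous E1cB), which gives quinone methide 14, a push–pull dienone whose methide carbon is the former C2 of the benzofuranone and is now electrophilic; the same base turns 13 into ylide 15. The carbon of 15 adds to the methide carbon, ring A regains its aromaticity, and the O7 phenoxide then displaces dimethyl sulfide from the benzylic carbon with inversion, so that the dihydrofuran ring closes by a 5-exo-tet O-alkylation. The closest known reaction type is the base-mediated formal (4+1) annulation of sulfonium ylides with ortho-quinone methides released in situ from ortho-hydroxybenzyl sulfones or esters, including its asymmetric variant under chiral urea catalysis; new here is a fully substituted methide carbon that bears an acyl and an aryloxy group and becomes a quaternary spiro centre. The spiro carbon is set in the C–C bond-forming step by the C2-symmetric bis-urea, which is expected to hold the two carbonyl oxygens of 14 by hydrogen bonds and to leave one face of the planar methide carbon open to 15; a first run shows which catalyst antipode delivers the drawn enantiomer. The benzylic carbon is set by the relative approach of 15 followed by inversion in the closure, the aryl group being expected on the side of the ring oxygen and away from the ketone carbon, but its configuration does not matter because step 10 removes it. Attack at the methide carbon in preference to the flavone and benzofuranone carbonyls is secured by the aromatisation it brings, and the intramolecular elimination to 14 should outrun O-benzylation of the phenoxide by 13 and acyl transfer of the benzoate to O7.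

Step 10
Reactants: 16 hexa-O-benzyl 8′-deoxy derivative of 18
Product: 17 hexa-O-benzyl ether of 18 (spiro carbon S and hemiketal carbon R)
Conditions: DDQ (1.5 equiv), CH2Cl2–pH 7 phosphate buffer (10:1), 0 °C to rt
Reagents that add atoms: water, O
Why: DDQ abstracts hydride from the one C–H bond that is both benzylic to a 4-alkoxyphenyl ring and α to an ether oxygen (the reactivity used to cleave 4-alkoxybenzyl ethers) and water captures the oxocarbenium ion; plain benzyl aryl ethers react far more slowly. The hemiketal carbon equilibrates through the ring-opened keto phenol and is expected to settle with the hydroxyl on the side of the ring ketone.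

Step 11
Reactants: 17 hexa-O-benzyl ether of 18
Product: 18 (2S,8′R)-3′,4,5′,6,8′-pentahydroxy-2′,8′-bis(4-hydroxyphenyl)spiro[benzofuran-2(3H),9′(8′H)-furo[2,3-h]chromene]-3,4′-dione (target)
Conditions: H2 (1 atm), Pd/C (10% palladium on carbon), THF–MeOH (1:1), rt; filtered as soon as hydrogen uptake ends
Reagents that add atoms: none
Why: Hydrogenolysis of six aryl benzyl ethers over palladium; the fully substituted hemiketal carbon and the flavonol enone are expected to be spared at one atmosphere and room temperature, and the spiro centre is not touched. The hemiketal again rests in its stable configuration.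

## Compound list

1 | kaempferol | O=c1c(O)c(-c2ccc(O)cc2)oc2cc(O)cc(O)c12 | starting material
2 | kaempferol 3,5,7,4′-tetraacetate | O=c1c(OC(C)=O)c(-c2ccc(OC(C)=O)cc2)oc2cc(OC(C)=O)cc(OC(C)=O)c12 | intermediate
3 | 7-O-(4-methoxybenzyl)kaempferol 3,5,4′-triacetate | O=c1c(OC(C)=O)c(-c2ccc(OC(C)=O)cc2)oc2cc(OCc3ccc(OC)cc3)cc(OC(C)=O)c12 | intermediate
4 | 7-O-(4-methoxybenzyl)kaempferol (not isolated) | O=c1c(O)c(-c2ccc(O)cc2)oc2cc(OCc3ccc(OC)cc3)cc(O)c12 | intermediate
5 | 3,5,4′-tri-O-benzyl-7-O-(4-methoxybenzyl)kaempferol | O=c1c(OCc2ccccc2)c(-c2ccc(OCc3ccccc3)cc2)oc2cc(OCc3ccc(OC)cc3)cc(OCc3ccccc3)c12 | intermediate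
6 | 3,5,4′-tri-O-benzyl-8-iodo-7-O-(4-methoxybenzyl)kaempferol | O=c1c(OCc2ccccc2)c(-c2ccc(OCc3ccccc3)cc2)oc2c(I)c(OCc3ccc(OC)cc3)cc(OCc3ccccc3)c12 | intermediate
7 | 4,6-dihydroxybenzofuran-3(2H)-one | O=C1COc2cc(O)cc(O)c12 | starting material
8 | 4,6-dibenzyloxybenzofuran-3(2H)-one | O=C1COc2cc(OCc3ccccc3)cc(OCc3ccccc3)c12 | intermediate
9 | potassium enolate of 4,6-dibenzyloxy-2-[3,5,4′-tribenzyloxy-7-(4-methoxybenzyloxy)flavon-8-yl]benzofuran-3(2H)-one (not isolated) | [K+].[O-]c1c(-c2c(OCc3ccc(OC)cc3)cc(OCc3ccccc3)c3c(=O)c(OCc4ccccc4)c(-c4ccc(OCc5ccccc5)cc4)oc23)oc2cc(OCc3ccccc3)cc(OCc3ccccc3)c12 | intermediate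
10 | 2-benzoyloxy-4,6-dibenzyloxy-2-[3,5,4′-tribenzyloxy-7-(4-methoxybenzyloxy)flavon-8-yl]benzofuran-3(2H)-one, racemic | O=C1c2c(OCc3ccccc3)cc(OCc3ccccc3)cc2OC1(OC(=O)c1ccccc1)c1c(OCc2ccc(OC)cc2)cc(OCc2ccccc2)c2c(=O)c(OCc3ccccc3)c(-c3ccc(OCc4ccccc4)cc3)oc12 | intermediate
11 | 2-benzoyloxy-4,6-dibenzyloxy-2-(3,5,4′-tribenzyloxy-7-hydroxyflavon-8-yl)benzofuran-3(2H)-one, racemic | O=C1c2c(OCc3ccccc3)cc(OCc3ccccc3)cc2OC1(OC(=O)c1ccccc1)c1c(O)cc(OCc2ccccc2)c2c(=O)c(OCc3ccccc3)c(-c3ccc(OCc4ccccc4)cc3)oc12 | intermediate
12 | 4-benzyloxybenzyl chloride | ClCc1ccc(OCc2ccccc2)cc1 | starting material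
13 | (4-benzyloxybenzyl)dimethylsulfonium tetrafluoroborate | C[S+](C)Cc1ccc(OCc2ccccc2)cc1.F[B-](F)(F)F | intermediate
14 | ortho-quinone methide: 4,6-dibenzyloxy-2-(3,5,4′-tribenzyloxy-7-oxoflavon-8(7H)-ylidene)benzofuran-3(2H)-one, double-bond geometry not fixed (not isolated) | O=C1c2c(OCc3ccccc3)cc(OCc3ccccc3)cc2OC1=C1C(=O)C=C(OCc2ccccc2)C2=C1OC(-c1ccc(OCc3ccccc3)cc1)=C(OCc1ccccc1)C2=O | intermediate
15 | (4-benzyloxybenzylidene)dimethylsulfurane, the ylide of 13 (not isolated) | C[S+](C)[CH-]c1ccc(OCc2ccccc2)cc1 | intermediate
16 | (2R,8′R)-3′,4,5′,6-tetrabenzyloxy-2′,8′-bis(4-benzyloxyphenyl)spiro[benzofuran-2(3H),9′(8′H)-furo[2,3-h]chromene]-3,4′-dione | O=C1c2c(OCc3ccccc3)cc(OCc3ccccc3)cc2O[C@@]12c1c(cc(OCc3ccccc3)c3c(=O)c(OCc4ccccc4)c(-c4ccc(OCc5ccccc5)cc4)oc13)O[C@@H]2c1ccc(OCc2ccccc2)cc1 | intermediate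
17 | (2S,8′R)-3′,4,5′,6-tetrabenzyloxy-2′,8′-bis(4-benzyloxyphenyl)-8′-hydroxyspiro[benzofuran-2(3H),9′(8′H)-furo[2,3-h]chromene]-3,4′-dione | O=C1c2c(OCc3ccccc3)cc(OCc3ccccc3)cc2O[C@@]12c1c(cc(OCc3ccccc3)c3c(=O)c(OCc4ccccc4)c(-c4ccc(OCc5ccccc5)cc4)oc13)O[C@]2(O)c1ccc(OCc2ccccc2)cc1 | intermediate
18 | (2S,8′R)-3′,4,5′,6,8′-pentahydroxy-2′,8′-bis(4-hydroxyphenyl)spiro[benzofuran-2(3H),9′(8′H)-furo[2,3-h]chromene]-3,4′-dione | O=C1c2c(O)cc(O)cc2O[C@@]12c1c(cc(O)c3c(=O)c(O)c(-c4ccc(O)cc4)oc13)O[C@]2(O)c1ccc(O)cc1 | target

## Step count and least certain steps

Total step count: 11. Longest linear sequence: 9 steps (1, 2, 3, 4, 6, 7, 9, 10, 11, from kaempferol).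

**Step 9 (key step, carries the label).** Three things may go wrong: facial discrimination at a fully substituted methide carbon may be poor; the benzoate may migrate to O7 or be replaced by water before the ylide arrives; and the phenoxide may be benzylated by the sulfonium salt. The fallback uses only known reaction types and sets out from enolate 9, generated from 6 and 8 exactly as in step 6.
- Instead of the peroxide, chloride 12 with NaI in DMF is added, and C-alkylation of the ketone enolate should give racemic 2-(4-benzyloxybenzyl)-4,6-dibenzyloxy-2-[3,5,4′-tribenzyloxy-7-(4-methoxybenzyloxy)flavon-8-yl]benzofuran-3(2H)-one F1.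
- Acidolysis as in step 7 should give the 7-hydroxy compound, 2-(4-benzyloxybenzyl)-4,6-dibenzyloxy-2-(3,5,4′-tribenzyloxy-7-hydroxyflavon-8-yl)benzofuran-3(2H)-one F2.
- DDQ (2.5 equiv) in wet CH2Cl2 should then oxidise the 4-alkoxybenzylic methylene twice. The first hydride abstraction is followed by capture by O7, giving the racemic form of 16 (either configuration at the benzylic carbon) F3; the second is followed by capture by water, giving the racemic form of 17 F4.
- Preparative chromatography of F4 on a chiral stationary phase returns the route at 17. Half of the material is lost unless an asymmetric phase-transfer benzylation is used for the first stage.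

**Step 6.** Oxidative addition and reductive elimination at a doubly ortho-substituted, electron-rich aryl iodide may be slow, so that self-condensation of 8, hydrodeiodination or premature autoxidation of the enolate take over. The fallback changes the bond-forming mode to C–H arylation of the aromatic enol ester and sets out from 8 and 6.
- O-Acylation of 8 (pivaloyl chloride, Et3N, DMAP, CH2Cl2) should give 4,6-dibenzyloxybenzofuran-3-yl pivalate F5.
- Direct arylation of its furan C2–H bond with 6 (Pd(OAc)2, PCy3·HBF4, K2CO3, pivalic acid, DMA, 100 °C) should give 4,6-dibenzyloxy-2-[3,5,4′-tribenzyloxy-7-(4-methoxybenzyloxy)flavon-8-yl]benzofuran-3-yl pivalate F6.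
- One equivalent of KOMe in THF–MeOH under argon releases enolate 9, and dibenzoyl peroxide added to the same flask returns the route at 10.

**Step 10.** Hydride abstraction may be slow, because the benzylic carbon is flanked by a quaternary carbon carrying a ketone and an aryloxy group, and prolonged exposure may start to oxidise the benzyl ethers. The fallback makes the oxidation phenol-assisted and sets out from 11.
- The silyl-protected salt [4-(tert-butyldimethylsilyloxy)benzyl]dimethylsulfonium tetrafluoroborate F7 is made from commercial 4-(tert-butyldimethylsilyloxy)benzyl bromide, Me2S and NaBF4.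
- The annulation of step 9 with F7 should give the analogue of 16 with a 4-(tert-butyldimethylsilyloxy)phenyl group at C8′, F8.
- Bu4NF buffered with acetic acid in THF at 0 °C should give the analogue of 16 with a free 4-hydroxyphenyl group at C8′, F9.
- DDQ (1.1 equiv) or Ag2O in wet CH2Cl2 should oxidise the 4-hydroxybenzylic position through a para-quinone methide, which takes up water and gives the penta-O-benzyl hemiketal with a free 4-hydroxyphenyl group at C8′, F10.
- Hydrogenolysis as in step 11 returns the route at 18.

**Step 11.** Hydrogenolysis of the benzylic hemiketal C–O bonds, reduction of the ring-opened aryl ketone, or incomplete cleavage of the hindered ethers may occur. The fallback is non-reductive and runs from 17 straight to 18: BCl3 with pentamethylbenzene as cation scavenger in CH2Cl2 at −78 °C, then aqueous work-up, which also re-forms the hemiketal if it has ionised. This fallback makes no new compound (F0).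

**Step 2.** Alkylation may go on to O4′, or acetyl groups may migrate under the basic conditions. The fallback separates the two events and sets out from 2: thiophenol and imidazole in N-methylpyrrolidone at 0 °C should remove the 7-acetate alone and give kaempferol 3,5,4′-triacetate F11. A Mitsunobu etherification with 4-methoxybenzyl alcohol (PPh3, diisopropyl azodicarboxylate, THF), which needs no base, returns the route at 3.

## Further compounds

F1 | step 9 | 2-(4-benzyloxybenzyl)-4,6-dibenzyloxy-2-[3,5,4′-tribenzyloxy-7-(4-methoxybenzyloxy)flavon-8-yl]benzofuran-3(2H)-one, racemic | O=C1c2c(OCc3ccccc3)cc(OCc3ccccc3)cc2OC1(Cc1ccc(OCc2ccccc2)cc1)c1c(OCc2ccc(OC)cc2)cc(OCc2ccccc2)c2c(=O)c(OCc3ccccc3)c(-c3ccc(OCc4ccccc4)cc3)oc12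
F2 | step 9 | 2-(4-benzyloxybenzyl)-4,6-dibenzyloxy-2-(3,5,4′-tribenzyloxy-7-hydroxyflavon-8-yl)benzofuran-3(2H)-one, racemic | O=C1c2c(OCc3ccccc3)cc(OCc3ccccc3)cc2OC1(Cc1ccc(OCc2ccccc2)cc1)c1c(O)cc(OCc2ccccc2)c2c(=O)c(OCc3ccccc3)c(-c3ccc(OCc4ccccc4)cc3)oc12
F3 | step 9 | racemic form of 16, either configuration at the benzylic carbon | O=C1c2c(OCc3ccccc3)cc(OCc3ccccc3)cc2OC12c1c(cc(OCc3ccccc3)c3c(=O)c(OCc4ccccc4)c(-c4ccc(OCc5ccccc5)cc4)oc13)OC2c1ccc(OCc2ccccc2)cc1
F4 | step 9 | racemic form of 17 | O=C1c2c(OCc3ccccc3)cc(OCc3ccccc3)cc2OC12c1c(cc(OCc3ccccc3)c3c(=O)c(OCc4ccccc4)c(-c4ccc(OCc5ccccc5)cc4)oc13)OC2(O)c1ccc(OCc2ccccc2)cc1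
F5 | step 6 | 4,6-dibenzyloxybenzofuran-3-yl pivalate | CC(C)(C)C(=O)Oc1coc2cc(OCc3ccccc3)cc(OCc3ccccc3)c12
F6 | step 6 | 4,6-dibenzyloxy-2-[3,5,4′-tribenzyloxy-7-(4-methoxybenzyloxy)flavon-8-yl]benzofuran-3-yl pivalate | CC(C)(C)C(=O)Oc1c(-c2c(OCc3ccc(OC)cc3)cc(OCc3ccccc3)c3c(=O)c(OCc4ccccc4)c(-c4ccc(OCc5ccccc5)cc4)oc23)oc2cc(OCc3ccccc3)cc(OCc3ccccc3)c12
F7 | step 10 | [4-(tert-butyldimethylsilyloxy)benzyl]dimethylsulfonium tetrafluoroborate | C[S+](C)Cc1ccc(O[Si](C)(C)C(C)(C)C)cc1.F[B-](F)(F)F
F8 | step 10 | analogue of 16 with a 4-(tert-butyldimethylsilyloxy)phenyl group at C8′ | O=C1c2c(OCc3ccccc3)cc(OCc3ccccc3)cc2O[C@@]12c1c(cc(OCc3ccccc3)c3c(=O)c(OCc4ccccc4)c(-c4ccc(OCc5ccccc5)cc4)oc13)O[C@@H]2c1ccc(O[Si](C)(C)C(C)(C)C)cc1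
F9 | step 10 | analogue of 16 with a free 4-hydroxyphenyl group at C8′ | O=C1c2c(OCc3ccccc3)cc(OCc3ccccc3)cc2O[C@@]12c1c(cc(OCc3ccccc3)c3c(=O)c(OCc4ccccc4)c(-c4ccc(OCc5ccccc5)cc4)oc13)O[C@@H]2c1ccc(O)cc1
F10 | step 10 | penta-O-benzyl ether of 18 with a free 4-hydroxyphenyl group at C8′ | O=C1c2c(OCc3ccccc3)cc(OCc3ccccc3)cc2O[C@@]12c1c(cc(OCc3ccccc3)c3c(=O)c(OCc4ccccc4)c(-c4ccc(OCc5ccccc5)cc4)oc13)O[C@]2(O)c1ccc(O)cc1
F0 | step 11 | none | none
F11 | step 2 | kaempferol 3,5,4′-triacetate | O=c1c(OC(C)=O)c(-c2ccc(OC(C)=O)cc2)oc2cc(O)cc(OC(C)=O)c12
A1 | alternative 1 | (8R,9R)-9-(3,5-dimethoxyphenoxy)-3,5,8-trimethoxy-2,8-bis(4-methoxyphenyl)-4-oxo-8,9-dihydro-4H-furo[2,3-h]chromene-9-carboxylic acid | COc1cc(OC)cc(O[C@]2(C(=O)O)c3c(cc(OC)c4c(=O)c(OC)c(-c5ccc(OC)cc5)oc34)O[C@]2(OC)c2ccc(OC)cc2)c1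
A2 | alternative 1 | hexa-O-methyl ether of 18 as its methyl ketal | O=C1c2c(OC)cc(OC)cc2O[C@@]12c1c(cc(OC)c3c(=O)c(OC)c(-c4ccc(OC)cc4)oc13)O[C@]2(OC)c1ccc(OC)cc1
A3 | alternative 2 | di-tert-butyl 2-(3,5-dibenzyloxyphenoxy)-2-(3,5,4′-tribenzyloxy-7-hydroxyflavon-8-yl)malonate | CC(C)(C)OC(=O)C(Oc1cc(OCc2ccccc2)cc(OCc2ccccc2)c1)(C(=O)OC(C)(C)C)c1c(O)cc(OCc2ccccc2)c2c(=O)c(OCc3ccccc3)c(-c3ccc(OCc4ccccc4)cc3)oc12
A4 | alternative 2 | tert-butyl 3,5-dibenzyloxy-2-(4-benzyloxyphenyl)-9-(3,5-dibenzyloxyphenoxy)-4,8-dioxo-8,9-dihydro-4H-furo[2,3-h]chromene-9-carboxylate, single enantiomer | CC(C)(C)OC(=O)[C@]1(Oc2cc(OCc3ccccc3)cc(OCc3ccccc3)c2)C(=O)Oc2cc(OCc3ccccc3)c3c(=O)c(OCc4ccccc4)c(-c4ccc(OCc5ccccc5)cc4)oc3c21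
A5 | alternative 3 | methyl 3,5-dibenzyloxy-2,8-bis(4-benzyloxyphenyl)-9-hydroxy-8-methoxy-4-oxo-8,9-dihydro-4H-furo[2,3-h]chromene-9-carboxylate, single stereoisomer | COC(=O)[C@@]1(O)c2c(cc(OCc3ccccc3)c3c(=O)c(OCc4ccccc4)c(-c4ccc(OCc5ccccc5)cc4)oc23)O[C@]1(OC)c1ccc(OCc2ccccc2)cc1
A6 | alternative 3 | 3,5-dibenzyloxy-2-(trimethylsilyl)phenyl trifluoromethanesulfonate | C[Si](C)(C)c1c(OCc2ccccc2)cc(OCc2ccccc2)cc1OS(=O)(=O)C(F)(F)F
A7 | alternative 3 | hexa-O-benzyl ether of 18 as its methyl ketal | O=C1c2c(OCc3ccccc3)cc(OCc3ccccc3)cc2O[C@@]12c1c(cc(OCc3ccccc3)c3c(=O)c(OCc4ccccc4)c(-c4ccc(OCc5ccccc5)cc4)oc13)O[C@]2(OC)c1ccc(OCc2ccccc2)cc1
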